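The numbers in the tables come from a simulation with constants of no real substance; the scatter is artificial.

Side product and substrate are the two contenders in cedar and maple: at their last readings the target stood at 8.3% in blue and 6.1% in green, less than the side product beside it.

| setting | blue | green | cedar | maple |
|---|---|---|---|---|
| substrate | 0.0087 M | 0.019 M | 0.013 M | 0.013 M |
| gas | 1 mM (held) | 1 mM (held) | 1.0 mM (held) | 1.0 mM (held) |
| remark | run made earlier | run made earlier |  |  |
| time |  |  | 3.0 h | 4.0 h |

| run | time / h | substrate / % | isomer of the product / % | target / % | side product / % |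
|---|---|---|---|---|---|
| blue | 0.133 | 97.3 | 0.4 | 0.1 | 2.1 |
| blue | 0.333 | 93.7 | 0 | 0.3 | 5.7 |
| blue | 0.667 | 87.8 | 0.4 | 1.7 | 10.8 |
| blue | 1.00 | 82.1 | 0 | 3.0 | 15.1 |
| blue | 1.33 | 77.4 | 0 | 4.0 | 19.5 |
| blue | 2.00 | 68.4 | 0 | 6.8 | 24.5 |
| blue | 2.50 | 61.7 | 0.2 | 8.3 | 28.7 |
| green | 0.333 | 87.9 | 0 | 1.2 | 12.6 |
| green | 0.667 | 78.1 | 0 | 1.6 | 21.1 |
| green | 1.00 | 70.2 | 0.4 | 1.8 | 28.7 |
| green | 1.33 | 62.6 | 0 | 2.1 | 34.6 |
| green | 1.50 | 59.8 | 0 | 3.5 | 36.8 |
| green | 2.00 | 52.3 | 0 | 4.4 | 43.0 |
| green | 2.50 | 45.8 | 0 | 6.1 | 47.4 |

(scatter of a reading: 0.5 percentage points)

- in percentages every species weighs as the substrate in it: one side product counts as two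
- what was read earlier has a scatter of 0.5 percentage points, one standard deviation
- at the start none of the gas is in solution

1. which of these there is most of at the end, counted by the substrate in it, cedar (substrate / isomer of the product / side product / target)
2. which of these there is most of at the end, counted by the substrate in it, maple (substrate / isomer of the product / side product / target)
3. final amount of the leader among these, as a percentage of the substrate charged, in cedar
4. final amount of the leader among these, as a percentage of the substrate charged, in maple

We therefore compare two times, the length t of the run and a crossover time t×. If substrate pairs off to side product, a second-order step, then side product over substrate, Q/A, grows as t/t×, with t× inversely proportional to the charge. The last readings give t× = 5.37 h in blue and 2.42 h in green, a ratio of 2.22 against 2.18 for the charges. Scaled to 0.013 M and averaged, they give 3.56 h, the time t× at which side product equals substrate.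

Cedar stops at t/t× = 0.842, so substrate should lead; maple stops at 1.12, so side product should. The target's mean pace in the two runs gives it 8.64% in cedar and 11.5% in maple. Sharing the rest in these ratios, we reckon 49.6% and 46.8% for the leaders.

The forecast, reckoned its own way, names substrate at 50.5% in cedar and side product at 46.5% in maple, saying “side product narrowly leads in maple”.

Cedar ends with substrate leading at 49.1%, and maple with side product at 47.7%.

    gas ⇌ partner, rate k1*(csat - [partner]) (kL = 1.36 h⁻¹)
    target ⇌ isomer of the product (K = 0.644, k = 0.0114 h⁻¹)
    2 substrate → side product (k = 10.6 M⁻¹ h⁻¹)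
    substrate + partner → target (k = 80.9 M⁻¹ h⁻¹)

Q/A stands at 0.857 in cedar and 1.16 in maple. The main reason for the gap in substrate between the two flasks is the difference in time: with cedar's length of run, maple's substrate stands at 49.1% instead of 41.0%, and side product takes the lead in maple at the ratio above. For a flask like maple with 0.052 M of substrate we reckon t× = 0.891 h, so t/t× = 4.49, and that flask ends with side product at 78.7% over substrate at 16.8%, a ratio of 4.68.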